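The 7-oxabicyclo[2.2.1]heptane is disconnected across C1–C2 and C3–C4. O7 with C1 (methyl-bearing), C4, C5 and C6 is 2-methylfuran. C2–C3 is the conjugated double bond of ethyl buta-2,3-dienoate, whose ester carbon becomes the first side-chain carbon and whose terminal CH2 on C3 is a latent gem-dimethyl group. One enantioselective Diels–Alder reaction under a chiral oxazaborolidinium Lewis acid therefore forms both ring bonds, the bicycle and both bridgehead stereocentres from two purchased achiral liquids. The adduct is then saturated, gem-dimethylated, epimerised at C2, extended by a B-alkyl Suzuki–Miyaura coupling and finally etherified with the coumarin.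

Key step: step 2

Assumption: the sense of induction is taken from the usual binding picture of α-unsubstituted enoates on this catalyst family (carbonyl on boron, α-C–H against the ring oxygen) combined with an endo transition state, which predicts the (1R,2R,4S) adduct from the (S)-diphenylprolinol catalyst; if the configuration found for 7 were opposite, the mirror-image catalyst would be used with no other change.

Design points checked against the target, which is (1R,2S,4S) in the oxabicycle with the side chain exo (syn to O7) and an E alkene: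
- Endo and exo cycloadducts formed on the same allenoate face have mirror-image bridgeheads, so the endo:exo ratio matters and the minor epimer must be removed before C2 is equilibrated.
- C2 is equilibrated at the aldehyde stage with a mild amine base, not through an ester enolate, because that enolate can expel the O7 bridge by β-elimination.
- The four-carbon unit is brought in as the E enol triflate of ethyl acetoacetate, which needs one step, no protecting group and no tin.

Step 1
Reactants: 1 (S)-α,α-diphenylprolinol; 2 2-methylphenylboronic acid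
Product: 3 (S)-3,3-diphenyl-1-(2-methylphenyl)tetrahydro-1H,3H-pyrrolo[1,2-c][1,3,2]oxazaborole
Conditions: toluene, reflux, Dean–Stark trap (4 Å MS), then concentration under argon; kept as a toluene stock solution
Reagents that add atoms: none
Why: Condensation of the amino alcohol with the boronic acid is driven to completion by azeotropic removal of water and does not touch the proline-derived stereocentre (oxazaborolidine formation).

Step 2
Reactants: 4 2-methylfuran; 5 ethyl buta-2,3-dienoate
Product: 6 ethyl (1R,2R,4S)-1-methyl-3-methylidene-7-oxabicyclo[2.2.1]hept-5-ene-2-carboxylate (ester endo, anti to O7)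
Conditions: 3 (20 mol%), Tf2NH (17 mol%), CH2Cl2, −25 °C, 10 min; then 5, then 4 (4 equiv), −78 °C (to −60 °C if slow); Et3N quench at −78 °C, cold filtration through silica
Reagents that add atoms: none
Why: Proposed new method: the cationic boron of protonated 3 binds the ester carbonyl of 5 with the α-C–H held against the catalyst ring oxygen, which lowers the LUMO of the conjugated Cα=Cβ bond only and leaves one of its faces open, so a concerted but asynchronous [4+2] addition follows in which the free furan α-carbon bonds first to the central allene carbon and the methylated furan carbon then bonds to Cα; the closest known reaction types are oxazaborolidinium-catalysed furan–acrylate Diels–Alder reactions and achiral Lewis-acid Diels–Alder additions of furans to allenic esters. The two new σ bonds (C1–C2 and C3–C4) close the six-membered carbocycle C1–C6 and, with it, the second five-membered ring O7–C1–C2–C3–C4, both in the one suprafacial intermolecular cycloaddition across the 2,5-positions of the furan. C1 and C4 are set together by the catalyst-shielded face of the allenoate combined with the endo approach of the furan, and C2 is set by the same face but is corrected in step 8. The step needs 1,2-regioselectivity, which the matched polarisation of 2-methylfuran and the allenoate should secure, site selectivity for the α,β- over the β,γ-bond, which conjugation with the bound carbonyl should secure, and facial plus endo selectivity, which rest on the catalyst and the low temperature. Because an exo adduct formed on the same allenoate face has mirror-image bridgeheads, it is an enantiomeric leak and is removed after step 3. Keeping Tf2NH below the amount of 3 and quenching cold with Et3N should suppress Friedel–Crafts addition of the furan, conjugation of the exocyclic alkene and cycloreversion.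

Step 3
Reactants: 6 ethyl (1R,2R,4S)-1-methyl-3-methylidene-7-oxabicyclo[2.2.1]hept-5-ene-2-carboxylate
Product: 7 ethyl (1R,2R,4S)-1-methyl-3-methylidene-7-oxabicyclo[2.2.1]heptane-2-carboxylate
Conditions: KO2CN=NCO2K, AcOH, MeOH, 0 °C to rt; chromatography on silica to remove the exo epimer; enantiomeric purity checked on a chiral column
Reagents that add atoms: none
Why: Diimide made in the flask should transfer H2 much faster to the strained C5=C6 bond than to the 1,1-disubstituted exocyclic alkene, under mildly acidic conditions that neither conjugate the β,γ-unsaturated ester nor allow cycloreversion, and no stereocentre is touched (diimide reduction).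

Step 4
Reactants: 7 ethyl (1R,2R,4S)-1-methyl-3-methylidene-7-oxabicyclo[2.2.1]heptane-2-carboxylate
Product: 8 ethyl (1R,2R,4S)-1-methylspiro[7-oxabicyclo[2.2.1]heptane-3,1'-cyclopropane]-2-carboxylate (oxabicycle numbered as in 7)
Conditions: Et2Zn (2 equiv), CH2I2 (4 equiv), ClCH2CH2Cl, 0 °C to rt
Reagents that add atoms: diiodomethane, ICI
Why: The zinc carbenoid should add CH2 across the unhindered exocyclic methylene, and because the two cyclopropane CH2 groups are identical no stereocentre arises at C3 (Simmons–Smith cyclopropanation).

Step 5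
Reactants: 8 ethyl (1R,2R,4S)-1-methylspiro[7-oxabicyclo[2.2.1]heptane-3,1'-cyclopropane]-2-carboxylate
Product: 9 ethyl (1R,2R,4S)-1,3,3-trimethyl-7-oxabicyclo[2.2.1]heptane-2-carboxylate (ester endo)
Conditions: H2 (3 atm), PtO2, AcOH, rt
Reagents that add atoms: none
Why: Hydrogenolysis of a 1,1-disubstituted cyclopropane cleaves the least hindered CH2–CH2 bond opposite the spiro carbon, so the ring should open to two methyl groups on C3 while the ester, the ether bridge and C2 stay intact (catalytic cyclopropane hydrogenolysis).

Step 6
Reactants: 9 ethyl (1R,2R,4S)-1,3,3-trimethyl-7-oxabicyclo[2.2.1]heptane-2-carboxylate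
Product: 10 [(1R,2S,4S)-1,3,3-trimethyl-7-oxabicyclo[2.2.1]heptan-2-yl]methanol (CH2OH endo; the C2 descriptor changes only through ligand priorities)
Conditions: LiAlH4, THF, 0 °C to rt; aqueous NaOH work-up
Reagents that add atoms: none
Why: Hydride reduction takes the hindered ester cleanly to the primary alcohol without affecting the ether bridge or C2 (LiAlH4 ester reduction).

Step 7
Reactants: 10 [(1R,2S,4S)-1,3,3-trimethyl-7-oxabicyclo[2.2.1]heptan-2-yl]methanol
Product: 11 (1R,2R,4S)-1,3,3-trimethyl-7-oxabicyclo[2.2.1]heptane-2-carbaldehyde (CHO endo)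
Conditions: Dess–Martin periodinane, CH2Cl2, rt
Reagents that add atoms: none
Why: The neutral hypervalent-iodine oxidant stops at the aldehyde and tolerates the neopentyl-like environment (Dess–Martin oxidation).

Step 8
Reactants: 11 (1R,2R,4S)-1,3,3-trimethyl-7-oxabicyclo[2.2.1]heptane-2-carbaldehyde
Product: 12 (1R,2S,4S)-1,3,3-trimethyl-7-oxabicyclo[2.2.1]heptane-2-carbaldehyde (CHO exo, syn to O7)
Conditions: DBU (0.3 equiv), toluene, rt to 40 °C until the epimer ratio is constant; chromatography, recovered 11 resubmitted
Reagents that add atoms: none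
Why: Reversible enolisation under a mild amine base should equilibrate C2 towards the exo aldehyde, where the formyl group lies beside the small oxygen bridge and avoids the endo hydrogen on C6, while the weak base disfavours β-elimination of the C1–O7 bond (thermodynamic epimerisation).

Step 9
Reactants: 12 (1R,2S,4S)-1,3,3-trimethyl-7-oxabicyclo[2.2.1]heptane-2-carbaldehyde
Product: 13 (1R,2S,4S)-2-ethenyl-1,3,3-trimethyl-7-oxabicyclo[2.2.1]heptane
Conditions: Ph3PCH3Br, KOtBu, THF, 0 °C to rt
Reagents that add atoms: methyltriphenylphosphonium bromide, C[P+](c1ccccc1)(c1ccccc1)c1ccccc1.[Br-]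
Why: The unstabilised ylide methylenates even hindered aldehydes quickly, and since C2 already holds the expected thermodynamic configuration any enolisation is harmless (Wittig methylenation).

Step 10
Reactants: 14 ethyl acetoacetate
Product: 15 ethyl (2E)-3-{[(trifluoromethyl)sulfonyl]oxy}but-2-enoate
Conditions: Tf2O, aq. Me4NOH, hexane (two-phase), 5–10 °C
Reagents that add atoms: trifluoromethanesulfonic anhydride, O=S(=O)(OS(=O)(=O)C(F)(F)F)C(F)(F)F
Why: With the non-coordinating tetramethylammonium counter-ion the enolate is not chelated and should be O-sulfonylated with the triflate trans to the ester, which is the E geometry that later places the incoming chain trans to the future CH2O carbon (stereoselective enol triflate formation).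

Step 11
Reactants: 13 (1R,2S,4S)-2-ethenyl-1,3,3-trimethyl-7-oxabicyclo[2.2.1]heptane; 15 ethyl (2E)-3-{[(trifluoromethyl)sulfonyl]oxy}but-2-enoate
Product: 17 ethyl (2E)-3-methyl-5-[(1R,2S,4S)-1,3,3-trimethyl-7-oxabicyclo[2.2.1]heptan-2-yl]pent-2-enoate, via B-alkyl-9-BBN borane 16 (not isolated)
Conditions: 9-BBN dimer, THF, 0 °C to rt; then aq. K3PO4, 15, Pd(dppf)Cl2 (5 mol%), DMF, rt to 50 °C
Reagents that add atoms: 9-borabicyclo[3.3.1]nonane, B1C2CCCC1CCC2 (its boron fragment is in 16 only; 17 keeps its hydrogen)
Why: Anti-Markovnikov hydroboration of the vinyl group gives the primary alkylborane, which should transmetallate under aqueous phosphate and couple with the enol triflate with retention of alkene geometry, fixing the E trisubstituted alkene (B-alkyl Suzuki–Miyaura coupling).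

Step 12
Reactants: 17 ethyl (2E)-3-methyl-5-[(1R,2S,4S)-1,3,3-trimethyl-7-oxabicyclo[2.2.1]heptan-2-yl]pent-2-enoate
Product: 18 (2E)-3-methyl-5-[(1R,2S,4S)-1,3,3-trimethyl-7-oxabicyclo[2.2.1]heptan-2-yl]pent-2-en-1-ol
Conditions: iBu2AlH (2.5 equiv), CH2Cl2, −78 to 0 °C; aq. potassium sodium tartrate
Reagents that add atoms: none
Why: The aluminium hydride reduces the enoate in the 1,2-sense to the allylic alcohol without touching the alkene geometry or the ether bridge (DIBAL-H ester reduction).

Step 13
Reactants: 18 (2E)-3-methyl-5-[(1R,2S,4S)-1,3,3-trimethyl-7-oxabicyclo[2.2.1]heptan-2-yl]pent-2-en-1-ol; 19 4-hydroxy-5-methylcoumarin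
Product: 20 5-methyl-4-{[(2E)-3-methyl-5-[(1R,2S,4S)-1,3,3-trimethyl-7-oxabicyclo[2.2.1]heptan-2-yl]pent-2-en-1-yl]oxy}-2H-chromen-2-one (CNP0245157.2)
Conditions: PPh3, DIAD, THF, 0 °C to rt
Reagents that add atoms: none
Why: The acidic 4-hydroxycoumarin protonates the phosphine–azodicarboxylate adduct and its C4 oxygen should displace the primary allylic oxyphosphonium in an SN2 step that changes neither the alkene geometry nor any stereocentre (Mitsunobu etherification).

Compound list
1 | (S)-α,α-diphenylprolinol | OC(c1ccccc1)(c1ccccc1)[C@@H]1CCCN1 | starting material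
2 | 2-methylphenylboronic acid | Cc1ccccc1B(O)O | starting material
3 | (S)-3,3-diphenyl-1-(2-methylphenyl)tetrahydro-1H,3H-pyrrolo[1,2-c][1,3,2]oxazaborole | Cc1ccccc1B1OC(c2ccccc2)(c2ccccc2)[C@@H]2CCCN12 | intermediate
4 | 2-methylfuran | Cc1ccco1 | starting material
5 | ethyl buta-2,3-dienoate | C=C=CC(=O)OCC | starting material
6 | ethyl (1R,2R,4S)-1-methyl-3-methylidene-7-oxabicyclo[2.2.1]hept-5-ene-2-carboxylate | CCOC(=O)[C@@H]1C(=C)[C@@H]2C=C[C@@]1(C)O2 | intermediate
7 | ethyl (1R,2R,4S)-1-methyl-3-methylidene-7-oxabicyclo[2.2.1]heptane-2-carboxylate | CCOC(=O)[C@@H]1C(=C)[C@@H]2CC[C@@]1(C)O2 | intermediate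
8 | ethyl (1R,2R,4S)-1-methylspiro[7-oxabicyclo[2.2.1]heptane-3,1'-cyclopropane]-2-carboxylate | CCOC(=O)[C@@H]1C3(CC3)[C@@H]2CC[C@@]1(C)O2 | intermediate
9 | ethyl (1R,2R,4S)-1,3,3-trimethyl-7-oxabicyclo[2.2.1]heptane-2-carboxylate | CCOC(=O)[C@@H]1C(C)(C)[C@@H]2CC[C@@]1(C)O2 | intermediate
10 | [(1R,2S,4S)-1,3,3-trimethyl-7-oxabicyclo[2.2.1]heptan-2-yl]methanol (endo) | OC[C@@H]1C(C)(C)[C@@H]2CC[C@@]1(C)O2 | intermediate
11 | (1R,2R,4S)-1,3,3-trimethyl-7-oxabicyclo[2.2.1]heptane-2-carbaldehyde (endo) | O=C[C@@H]1C(C)(C)[C@@H]2CC[C@@]1(C)O2 | intermediate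
12 | (1R,2S,4S)-1,3,3-trimethyl-7-oxabicyclo[2.2.1]heptane-2-carbaldehyde (exo) | O=C[C@H]1C(C)(C)[C@@H]2CC[C@@]1(C)O2 | intermediate
13 | (1R,2S,4S)-2-ethenyl-1,3,3-trimethyl-7-oxabicyclo[2.2.1]heptane | C=C[C@H]1C(C)(C)[C@@H]2CC[C@@]1(C)O2 | intermediate
14 | ethyl acetoacetate | CCOC(=O)CC(C)=O | starting material
15 | ethyl (2E)-3-{[(trifluoromethyl)sulfonyl]oxy}but-2-enoate | CCOC(=O)/C=C(\C)OS(=O)(=O)C(F)(F)F | intermediate
16 | 9-{2-[(1R,2S,4S)-1,3,3-trimethyl-7-oxabicyclo[2.2.1]heptan-2-yl]ethyl}-9-borabicyclo[3.3.1]nonane | B1(C2CCCC1CCC2)CC[C@H]1C(C)(C)[C@@H]2CC[C@@]1(C)O2 | intermediate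
17 | ethyl (2E)-3-methyl-5-[(1R,2S,4S)-1,3,3-trimethyl-7-oxabicyclo[2.2.1]heptan-2-yl]pent-2-enoate | CCOC(=O)/C=C(\C)CC[C@H]1C(C)(C)[C@@H]2CC[C@@]1(C)O2 | intermediate
18 | (2E)-3-methyl-5-[(1R,2S,4S)-1,3,3-trimethyl-7-oxabicyclo[2.2.1]heptan-2-yl]pent-2-en-1-ol | C/C(=C\CO)CC[C@H]1C(C)(C)[C@@H]2CC[C@@]1(C)O2 | intermediate
19 | 4-hydroxy-5-methylcoumarin | Cc1cccc2oc(=O)cc(O)c12 | starting material
20 | 5-methyl-4-{[(2E)-3-methyl-5-[(1R,2S,4S)-1,3,3-trimethyl-7-oxabicyclo[2.2.1]heptan-2-yl]pent-2-en-1-yl]oxy}-2H-chromen-2-one | C/C(=C\COc1cc(=O)oc2cccc(C)c12)CC[C@H]1C(C)(C)[C@@H]2CC[C@@]1(C)O2 | target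

Total step count: 13.
Longest linear sequence: 11 steps (steps 2–9 and 11–13) from 2-methylfuran and ethyl buta-2,3-dienoate; steps 1 and 10 are one-step side branches (12 if the catalyst preparation is counted in line).

Steps most likely to fail

Step 2. The cycloaddition may show weak facial discrimination or a poor endo:exo ratio, or the furan may be consumed by Friedel–Crafts-type conjugate addition before the second bond closes. The fallback uses known chemistry and sets out from 4 and 5: they are combined without the chiral catalyst, thermally in excess 4 or with ZnI2 in CH2Cl2, as in the established achiral furan–allenic ester cycloaddition. This should give 6 together with its mirror image, ethyl (1S,2S,4R)-1-methyl-3-methylidene-7-oxabicyclo[2.2.1]hept-5-ene-2-carboxylate F1. Diimide reduction as in step 3 then gives 7 accompanied by its enantiomer, ethyl (1S,2S,4R)-1-methyl-3-methylidene-7-oxabicyclo[2.2.1]heptane-2-carboxylate F2. After removal of the exo epimers on silica, the racemate is resolved by preparative chromatography on a polysaccharide-carbamate chiral phase, F2 is discarded, and the route is rejoined at 7.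

Step 8. The equilibration may settle at an unfavourable exo:endo ratio, or material may be lost through β-elimination of the oxygen bridge from the enolate. The fallback sets out from 11 and fixes C2 by kinetic radical trapping. Pinnick oxidation (NaClO2, NaH2PO4, 2-methylbut-2-ene, tBuOH/H2O) gives (1R,2R,4S)-1,3,3-trimethyl-7-oxabicyclo[2.2.1]heptane-2-carboxylic acid F3. N-Hydroxyphthalimide and diisopropylcarbodiimide convert it into 1,3-dioxoisoindolin-2-yl (1R,2R,4S)-1,3,3-trimethyl-7-oxabicyclo[2.2.1]heptane-2-carboxylate F4. Visible-light decarboxylative Giese addition to but-3-en-2-one (Ru(bpy)3(PF6)2, Hantzsch ester, iPr2NEt, blue LED, CH2Cl2) passes through the planar C2 radical, which should be trapped on the exo face beside the small oxygen bridge and away from the C5–C6 bridge. This gives 4-[(1R,2S,4S)-1,3,3-trimethyl-7-oxabicyclo[2.2.1]heptan-2-yl]butan-2-one F5. Horner–Wadsworth–Emmons olefination with triethyl phosphonoacetate and NaH in THF, with separation of the minor Z isomer, returns the route at 17 and bypasses steps 8, 9 and 11.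

Step 13. The ambident coumarin anion may be alkylated at the lactone oxygen to give a 2-alkoxychromone, or the allylic oxyphosphonium may react with allylic transposition. The fallback sets out from 19: POCl3 with BnEt3NCl in MeCN at reflux gives 4-chloro-5-methylcoumarin F6. The sodium alkoxide of 18 (NaH, THF, 0 °C to rt) then displaces chloride by addition–elimination at C4, which can only give the 4-O-ether and leaves the allylic C–O bond untouched. This returns the route at 20.

Further compounds
F1 | step 2 | ethyl (1S,2S,4R)-1-methyl-3-methylidene-7-oxabicyclo[2.2.1]hept-5-ene-2-carboxylate | CCOC(=O)[C@H]1C(=C)[C@H]2C=C[C@]1(C)O2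
F2 | step 2 | ethyl (1S,2S,4R)-1-methyl-3-methylidene-7-oxabicyclo[2.2.1]heptane-2-carboxylate | CCOC(=O)[C@H]1C(=C)[C@H]2CC[C@]1(C)O2
F3 | step 8 | (1R,2R,4S)-1,3,3-trimethyl-7-oxabicyclo[2.2.1]heptane-2-carboxylic acid | OC(=O)[C@@H]1C(C)(C)[C@@H]2CC[C@@]1(C)O2
F4 | step 8 | 1,3-dioxoisoindolin-2-yl (1R,2R,4S)-1,3,3-trimethyl-7-oxabicyclo[2.2.1]heptane-2-carboxylate | O=C(ON1C(=O)c2ccccc2C1=O)[C@@H]1C(C)(C)[C@@H]2CC[C@@]1(C)O2
F5 | step 8 | 4-[(1R,2S,4S)-1,3,3-trimethyl-7-oxabicyclo[2.2.1]heptan-2-yl]butan-2-one | CC(=O)CC[C@H]1C(C)(C)[C@@H]2CC[C@@]1(C)O2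
F6 | step 13 | 4-chloro-5-methylcoumarin | Cc1cccc2oc(=O)cc(Cl)c12
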